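# Proposal: 3β-acetoxy-9α-hydroxy-labd-13-en-16,15-olide (21) by a Michael–aldol double ring closure

Labdane numbering is used throughout: ring A = C1–C5 and C10, ring B = C5–C10. Bicyclic intermediates are named as 4,4,8,10-tetramethyl decalins in this numbering.

## The problem

Target 21 is a trans-decalin whose C9 carries a tertiary hydroxyl and a two-carbon tether to the α-carbon of a butenolide; C3 bears an acetate, C4 a gem-dimethyl group, C8 and C10 one methyl each. Five stereocentres must be set (C3, C5, C8, C9, C10). Three are contiguous, and C9 is a fully substituted carbinol between the quaternary C10 and the methyl-bearing C8.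

Only C3 can reasonably be made by reagent control in an open chain. Next to the gem-dimethyl group it can steer C5 and C10 through a chair, and C8 can be corrected by enolisation while a carbonyl sits at C7. C9 cannot be epimerised directly, so it must come out right in the bond-forming event or through a reversible one.

The tertiary C9 hydroxyl is the fragile group. β to a C7 carbonyl it can leave by E1cB or retro-aldol, it ionises in strong acid, and under base it can add to C14 of the finished butenolide. The acetate and the butenolide forbid strong base late in the route.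

The enabling feature is that C9 is 1,3 to C7 in ring B and that C9 and C7 are 1,5 across C10–C5–C6. With a temporary ketone at C7, C8–C9 is an aldol bond and the ring-fusion bond C5–C10 is a Michael bond between the enolate of a C9 ketone and a C5=C6–C7 enone. Both rings and four stereocentres can then arise from a chain that holds C3 alone. The price is that the intermediate 1,5-diketone can close its aldol in two six-membered ways.

## Retrosynthesis

**Butenolide and acetate (21 ⇒ 19 ⇒ 17 ⇒ 15 + 16).** The C13=C14 double bond and the C3 acetate are removed together: 21 comes from triol lactone 19 by acetylation of both secondary hydroxyls and β-elimination of the C14 acetate. Only C13 carries an acidic hydrogen, so the double bond can form nowhere else. Lactone 19 is opened to hydroxy ester 17, and cutting C13–C14 gives ester 15 and the silylated glycolaldehyde 16. The chain already ends in the C16 ester with C13 as its α-carbon, so one aldol brings in C14 and C15. Oxidising a furan or isomerising an alkylidene lactone would give regioisomer problems. The forward reactions must work in the presence of the free tertiary C9 hydroxyl.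

**C7 carbonyl (15 ⇒ 14 ⇒ 13).** A ketone is put back at C7. It is the device that turns C8–C9 into an aldol bond and C5–C10 into a Michael bond, and it costs two steps to remove. The removal must not touch the β-hydroxyl, which speaks for the tosylhydrazone 14 reduced under neutral conditions.

**Both rings (13 ⇒ 12 ⇒ 11).** C8–C9 (aldol) and C5–C10 (Michael) are cut in one operation, through the monocyclic diketone 12, back to the acyclic enone–keto ester 11. The neighbouring cut at C9–C11 (adding the chain to a 9-ketone) is rejected: a nucleophile would approach anti to the axial C10 methyl and put the hydroxyl on the wrong face. Precursor 11 has one stereocentre and no ring. The forward step must find the C10 enolate, use C3 to choose the face of the chair, close the aldol from C8 and not from C11, and stop at the ketol. A tert-butyl ester is chosen so that the C9 alkoxide does not lactonise.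

**Enone (11 ⇒ 9 + 10, 9 ⇒ 8).** C5=C6 is cut by Horner–Wadsworth–Emmons into aldehyde 9 and phosphonate 10. Aldehyde 9 comes from the vinyl group of 8 by ozonolysis. The vinyl group is a masked aldehyde that needs no reduction next to the ketone and the ester, which a route through a C5 carboxylic ester would require.

**Protecting groups and ring opening (8 ⇒ 7 ⇒ 6 ⇒ 5).** The silyl ether and tert-butyl ester are removed to give hydroxy keto acid 6. Its 5-oxo acid chain with a methyl on C6 is reconnected (C1 to C6 of the acid) to the 2,2-disubstituted cyclohexane-1,3-dione 5. The retro-Claisen opening delivers C9 to C16 with the C10 methyl in one step, and either carbonyl gives the same product.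

**C3 and the gem-dimethyl unit (5 ⇒ 3 + 4, 3 ⇒ 1 + 2).** The C3–C4 bond is cut by asymmetric prenylation of aldehyde 3 with a borane made from allene 4. This sets C3 and brings the quaternary C4 and the vinyl group at once. Aldehyde 3 is the Michael adduct of dione 1 and acrolein 2.

## Roads not taken

**Alternative 1:** The cut is through C11–C12, C12–C13 and the C9–O bond. Tetronic acid A3 and formaldehyde A4 would condense to heterodiene A5, whose oxadiene would add to the exocyclic C9=C11 alkene of decalin A2 to give spiro adduct A1.
- Merits: convergent; the butenolide carbons arrive whole; the oxygen should add to C9 from the face away from the C10 methyl, which is arguably a safer way to set C9 than an aldol.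
- Weak points: A2 is itself a complete decalin with four stereocentres and must be made first. The alkene is 1,1-disubstituted next to a quaternary carbon and is a poor partner for an inverse-demand cycloaddition, while A5 readily takes up a second molecule of A3. A1 still has oxygen on C14; removing it means breaking the O–C14 bond, whereas acid would rather break the tertiary C9–O bond.
- Comparison: this road is better for C9 and the side chain. The chosen plan builds the decalin and the C9 carbinol in one step from 11 and needs no deoxygenation at C14.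

**Alternative 2:** The cut is across C7–C8 and C9–C10. Ring A silyloxydiene A7 and the chiral ethylidene dioxolanone A8 would combine in a Diels–Alder reaction to give spiro cycloadduct A6.
- Merits: convergent; the auxiliary sets C9 absolutely; the alkene geometry of A8 fixes C8 against C9.
- Weak points: the C9–C10 bond joins two fully substituted carbons, one on a tetrasubstituted diene terminus beside a gem-dimethyl group, so the cycloaddition would be slow and its facial sense relative to C3 unproven. C11 arrives as a carboxyl carbon and must be reduced and extended by C12 and C13 before the butenolide. C5 and a C6 oxygen are left for later steps.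
- Comparison: absolute control of C9 is better here. The chosen plan has the full C11–C16 chain in place when the rings close, and C5 is set in the same step.

**Alternative 3:** The cut is through C4–C5 and C9–C10. A Lewis acid would open the epoxide of epoxy keto ester A10; the alkene closes ring A and the enol carbon of the β-keto ester closes ring B, giving bicyclic keto ester A9.
- Merits: the closest to known practice; C3, C5 and C10 follow from one epoxide centre with good reliability; A10 is made in few steps.
- Weak points: A9 lacks the C8 methyl, the C9 hydroxyl and all of C12–C16. Methylenation and reduction at C8, hydroxylation at C9 and a long chain extension from the C11 ester would follow, and such bicyclisations compete with O-termination and monocyclisation.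
- Comparison: this road is safer for ring-A stereochemistry. The chosen plan answers with step economy after ring closure, since 13 already holds the C9 hydroxyl, the C8 methyl and the chain.

Key step: step 8

Assumption: the prenylborane from (−)-α-pinene is taken to deliver the prenyl group to the Re face of aldehyde 3, by analogy with allyl transfer from the same borane family; if the sense is opposite, the enantiomeric borane is used.

## Route

Step 1
Reactants: 1 2-methylcyclohexane-1,3-dione; 2 acrolein
Product: 3 3-(1-methyl-2,6-dioxocyclohexyl)propanal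
Conditions: H2O, rt
Reagents that add atoms: none
Why: Michael addition of the acidic cyclic 1,3-dione to acrolein runs in water without added base, which avoids the base-induced aldol closure of 3; no stereocentre is formed.

Step 2
Reactants: 3 3-(1-methyl-2,6-dioxocyclohexyl)propanal; 4 3-methylbuta-1,2-diene
Product: 5 2-[(3S)-3-hydroxy-4,4-dimethylhex-5-en-1-yl]-2-methylcyclohexane-1,3-dione
Conditions: (+)-Ipc2BH, THF, −25 → 0 °C; then 3, Et2O, −78 °C; HOCH2CH2NH2, rt
Reagents that add atoms: none
Why: Brown-type asymmetric prenylation: hydroboration of 4 gives the prenylborane, whose γ-carbon adds to the aldehyde through a chair transition state with allylic transposition. The isopinocampheyl groups set C3 (S) by reagent control and the step installs the gem-dimethyl carbon and the vinyl group; the ring ketones do not react with allylboranes at −78 °C.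

Step 3
Reactants: 5 2-[(3S)-3-hydroxy-4,4-dimethylhex-5-en-1-yl]-2-methylcyclohexane-1,3-dione
Product: 6 (9S)-9-hydroxy-6,10,10-trimethyl-5-oxododec-11-enoic acid (C6 epimers)
Conditions: NaOH (2 M aq.), THF, rt → 45 °C; then HCl (1 M), 0 °C
Reagents that add atoms: sodium hydroxide [Na+].[OH-]
Why: Retro-Claisen cleavage of a non-enolisable 2,2-disubstituted 1,3-diketone by hydroxide; both carbonyls lead to the same keto acid, and any hemiketal or lactone formed from the free hydroxyl is opened to the same product. The new methyl-bearing centre is left as a mixture because it becomes an enolate in step 8.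

Step 4
Reactants: 6 (9S)-9-hydroxy-6,10,10-trimethyl-5-oxododec-11-enoic acid
Product: 7 tert-butyl (9S)-9-hydroxy-6,10,10-trimethyl-5-oxododec-11-enoate
Conditions: Cl3CC(=NH)OtBu, CH2Cl2–cyclohexane, rt
Reagents that add atoms: tert-butyl 2,2,2-trichloroacetimidate CC(C)(C)OC(=N)C(Cl)(Cl)Cl
Why: tert-Butyl transfer from the trichloroacetimidate to a carboxylic acid needs no added acid, so the hindered secondary alcohol is not etherified and the alkene is untouched.

Step 5
Reactants: 7 tert-butyl (9S)-9-hydroxy-6,10,10-trimethyl-5-oxododec-11-enoate
Product: 8 tert-butyl (9S)-9-(tert-butyldimethylsilyloxy)-6,10,10-trimethyl-5-oxododec-11-enoate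
Conditions: TBSOTf, 2,6-lutidine, CH2Cl2, −78 → 0 °C
Reagents that add atoms: tert-butyldimethylsilyl trifluoromethanesulfonate CC(C)(C)[Si](C)(C)OS(=O)(=O)C(F)(F)F
Why: Silylation of a neopentyl-type secondary alcohol needs the silyl triflate; tert-butyl esters and ketones tolerate it at low temperature. The ether blocks vinylogous retro-aldol fragmentation of C3–C4 once the enone is in place.

Step 6
Reactants: 8 tert-butyl (9S)-9-(tert-butyldimethylsilyloxy)-6,10,10-trimethyl-5-oxododec-11-enoate
Product: 9 tert-butyl (9S)-9-(tert-butyldimethylsilyloxy)-6,10,10-trimethyl-5,11-dioxoundecanoate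
Conditions: O3, CH2Cl2, −78 °C; then PPh3, −78 °C → rt
Reagents that add atoms: ozone [O-][O+]=O
Why: Ozonolysis with reductive work-up unmasks the C5 aldehyde; it is α-quaternary, so it can neither enolise nor lose the β-silyloxy group, and it is used without storage.

Step 7
Reactants: 9 tert-butyl (9S)-9-(tert-butyldimethylsilyloxy)-6,10,10-trimethyl-5,11-dioxoundecanoate; 10 diethyl (2-oxobutyl)phosphonate
Product: 11 tert-butyl (9S,11E)-9-(tert-butyldimethylsilyloxy)-6,10,10-trimethyl-5,13-dioxopentadec-11-enoate
Conditions: LiCl, iPr2NEt, MeCN, rt
Reagents that add atoms: none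
Why: Horner–Wadsworth–Emmons olefination under Masamune–Roush conditions: only the β-ketophosphonate is acidic enough for LiCl and amine, so the remote ketone is not enolised and cannot attack the aldehyde; the stabilised phosphonate gives the E enone.

Step 8
Reactants: 11 tert-butyl (9S,11E)-9-(tert-butyldimethylsilyloxy)-6,10,10-trimethyl-5,13-dioxopentadec-11-enoate
Product: 13 tert-butyl 4-[3β-(tert-butyldimethylsilyloxy)-9α-hydroxy-4,4,8α,10β-tetramethyl-7-oxo-5α-decalin-9β-yl]butanoate, via Michael adduct 12 (not isolated)
Conditions: KOtBu (0.3 equiv), THF–t-BuOH (10:1), −20 → 10 °C; aq. NH4Cl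
Reagents that add atoms: none
Why: Catalytic tert-butoxide equilibrates the ketone enolates of 11, and only the C10 enolate can reach the enone through a six-membered transition state (the C11 enolate would need an eight-membered one), so ring A closes by a 6-(enolexo)-exo-trig Michael addition at C5 to give 12. Proton exchange then places the enolate on C8 of the C7 ketone, which adds to the C9 carbonyl and closes ring B by a 6-(enolendo)-exo-trig aldol addition; the closest known reaction type is the intramolecular Michael addition of a ketone enolate to an enone followed by Robinson-type ketol formation from the 1,5-diketone, run in one flask. C5 and C10 are set in a chair transition state of ring A with the C3 silyloxy group equatorial and the enolate and enone units trans-diequatorial, which puts the C10 methyl axial and H5 on the opposite face. C8 is set by reversible enolisation next to C7 and should settle with its methyl equatorial. C9 is set in the aldol step, where the carbonyl oxygen should take the axial position that lets potassium bridge it to the C7 enolate oxygen while the chain goes equatorial; the aldol is reversible, so this centre can correct itself. The step needs four selectivities: Michael regiochemistry (secured by ring size); the face relative to C3 (secured by the equatorial silyl ether beside the gem-dimethyl group); C8 over C11 as aldol donor (not secured by ring size, since the C11 enolate can close a six-membered ketol on C7; it rests on the base being regenerated at the C7 carbonyl after the Michael step and on stopping before full equilibration); and arrest at the ketol (catalytic base, low temperature, and a tert-butyl ester that keeps the C9 alkoxide from lactonising).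

Step 9
Reactants: 13 tert-butyl 4-[3β-(tert-butyldimethylsilyloxy)-9α-hydroxy-4,4,8α,10β-tetramethyl-7-oxo-5α-decalin-9β-yl]butanoate
Product: 14 C7 p-toluenesulfonylhydrazone of 13
Conditions: TsNHNH2, MeOH, rt → 40 °C
Reagents that add atoms: p-toluenesulfonohydrazide Cc1ccc(cc1)S(=O)(=O)NN
Why: Condensation of the ketone with the sulfonyl hydrazide under neutral conditions, chosen so that the β-hydroxyl is not lost; C8 remains epimerisable through the ene-hydrazine and should stay equatorial.

Step 10
Reactants: 14 C7 p-toluenesulfonylhydrazone of 13
Product: 15 tert-butyl 4-[3β-(tert-butyldimethylsilyloxy)-9α-hydroxy-4,4,8α,10β-tetramethyl-5α-decalin-9β-yl]butanoate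
Conditions: catecholborane, CHCl3, 0 °C → rt; then NaOAc·3H2O, reflux
Reagents that add atoms: none
Why: Caglioti-type tosylhydrazone reduction under Kabalka conditions: catecholborane adds to C=N, acetate expels sulfinate to give a diazene, and loss of N2 leaves the C7 methylene. One equivalent of borane is consumed by the tertiary hydroxyl and released on work-up; the ester and silyl ether are untouched. From here no centre can epimerise.

Step 11
Reactants: 15 tert-butyl 4-[3β-(tert-butyldimethylsilyloxy)-9α-hydroxy-4,4,8α,10β-tetramethyl-5α-decalin-9β-yl]butanoate; 16 (tert-butyldimethylsilyloxy)acetaldehyde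
Product: 17 tert-butyl 4-(tert-butyldimethylsilyloxy)-2-{2-[3β-(tert-butyldimethylsilyloxy)-9α-hydroxy-4,4,8α,10β-tetramethyl-5α-decalin-9β-yl]ethyl}-3-hydroxybutanoate (C13 and C14 diastereomers)
Conditions: LiN(iPr)2 (2.3 equiv), THF, −78 °C; then 16, −78 °C; aq. NH4Cl
Reagents that add atoms: none
Why: Aldol addition of the lithium enolate of the tert-butyl ester (formed beside the C9 alkoxide) to the aldehyde, which forms C13–C14; the two new centres are a mixture, and both become sp2 or are removed in steps 12 and 13.

Step 12
Reactants: 17 tert-butyl 4-(tert-butyldimethylsilyloxy)-2-{2-[3β-(tert-butyldimethylsilyloxy)-9α-hydroxy-4,4,8α,10β-tetramethyl-5α-decalin-9β-yl]ethyl}-3-hydroxybutanoate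
Product: 19 3-{2-[3β,9α-dihydroxy-4,4,8α,10β-tetramethyl-5α-decalin-9β-yl]ethyl}-4-hydroxydihydrofuran-2(3H)-one, via silyl hydroxy lactone 18 (not isolated)
Conditions: Bu4NF, THF, 0 °C → 45 °C; aq. NH4Cl
Reagents that add atoms: none
Why: Fluoride desilylation: the primary C15 alkoxide is freed first and attacks the tert-butyl ester in a 5-exo-trig lactonisation that expels tert-butoxide to give 18; the hindered C3 silyl ether is cleaved on warming.

Step 13
Reactants: 19 3-{2-[3β,9α-dihydroxy-4,4,8α,10β-tetramethyl-5α-decalin-9β-yl]ethyl}-4-hydroxydihydrofuran-2(3H)-one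
Product: 21 3β-acetoxy-9α-hydroxy-labd-13-en-16,15-olide (target), via diacetate 20 (not isolated)
Conditions: Ac2O, Et3N, DMAP (cat.), CH2Cl2, 0 °C → rt
Reagents that add atoms: acetic anhydride CC(=O)OC(C)=O
Why: Acetylation of the two secondary hydroxyls (the hindered tertiary C9 hydroxyl does not react) followed by E1cB elimination of the β-acetoxy lactone with the amine base; only C13 carries an acidic hydrogen, so the double bond forms at C13=C14 and the C3 acetate of the target is installed in the same flask.

## Compound list

1 | 2-methylcyclohexane-1,3-dione | CC1C(=O)CCCC1=O | starting material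
2 | acrolein | C=CC=O | starting material
3 | 3-(1-methyl-2,6-dioxocyclohexyl)propanal | CC1(CCC=O)C(=O)CCCC1=O | intermediate
4 | 3-methylbuta-1,2-diene | CC(C)=C=C | starting material
5 | 2-[(3S)-3-hydroxy-4,4-dimethylhex-5-en-1-yl]-2-methylcyclohexane-1,3-dione (may rest as its bicyclic hemiketal) | CC1(CC[C@H](O)C(C)(C)C=C)C(=O)CCCC1=O | intermediate
6 | (9S)-9-hydroxy-6,10,10-trimethyl-5-oxododec-11-enoic acid (C6 epimers) | OC(=O)CCCC(=O)C(C)CC[C@H](O)C(C)(C)C=C | intermediate
7 | tert-butyl (9S)-9-hydroxy-6,10,10-trimethyl-5-oxododec-11-enoate (C6 epimers) | CC(C)(C)OC(=O)CCCC(=O)C(C)CC[C@H](O)C(C)(C)C=C | intermediate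
8 | tert-butyl (9S)-9-(tert-butyldimethylsilyloxy)-6,10,10-trimethyl-5-oxododec-11-enoate (C6 epimers) | CC(C)(C)OC(=O)CCCC(=O)C(C)CC[C@H](O[Si](C)(C)C(C)(C)C)C(C)(C)C=C | intermediate
9 | tert-butyl (9S)-9-(tert-butyldimethylsilyloxy)-6,10,10-trimethyl-5,11-dioxoundecanoate (C6 epimers) | CC(C)(C)OC(=O)CCCC(=O)C(C)CC[C@H](O[Si](C)(C)C(C)(C)C)C(C)(C)C=O | intermediate
10 | diethyl (2-oxobutyl)phosphonate | CCC(=O)CP(=O)(OCC)OCC | starting material
11 | tert-butyl (9S,11E)-9-(tert-butyldimethylsilyloxy)-6,10,10-trimethyl-5,13-dioxopentadec-11-enoate (C6 epimers) | CCC(=O)/C=C/C(C)(C)[C@@H](O[Si](C)(C)C(C)(C)C)CCC(C)C(=O)CCCC(=O)OC(C)(C)C | intermediate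
12 | tert-butyl 5-[4-(tert-butyldimethylsilyloxy)-1,3,3-trimethyl-2-(2-oxobutyl)cyclohexyl]-5-oxopentanoate (ring A only; C3, C5 and C10 as in 13) | CC(C)(C)[Si](C)(C)O[C@H]1CC[C@@](C(=O)CCCC(=O)OC(C)(C)C)(C)[C@@H](CC(=O)CC)C1(C)C | intermediate
13 | tert-butyl 4-[3β-(tert-butyldimethylsilyloxy)-9α-hydroxy-4,4,8α,10β-tetramethyl-7-oxo-5α-decalin-9β-yl]butanoate | CC(C)(C)[Si](C)(C)O[C@H]1CC[C@@]2(C)[C@@H](CC(=O)[C@@H](C)[C@]2(O)CCCC(=O)OC(C)(C)C)C1(C)C | intermediate
14 | C7 p-toluenesulfonylhydrazone of 13 | CC(C)(C)[Si](C)(C)O[C@H]1CC[C@@]2(C)[C@@H](CC(=NNS(=O)(=O)c3ccc(C)cc3)[C@@H](C)[C@]2(O)CCCC(=O)OC(C)(C)C)C1(C)C | intermediate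
15 | tert-butyl 4-[3β-(tert-butyldimethylsilyloxy)-9α-hydroxy-4,4,8α,10β-tetramethyl-5α-decalin-9β-yl]butanoate | CC(C)(C)[Si](C)(C)O[C@H]1CC[C@@]2(C)[C@@H](CC[C@@H](C)[C@]2(O)CCCC(=O)OC(C)(C)C)C1(C)C | intermediate
16 | (tert-butyldimethylsilyloxy)acetaldehyde | O=CCO[Si](C)(C)C(C)(C)C | starting material
17 | tert-butyl 4-(tert-butyldimethylsilyloxy)-2-{2-[3β-(tert-butyldimethylsilyloxy)-9α-hydroxy-4,4,8α,10β-tetramethyl-5α-decalin-9β-yl]ethyl}-3-hydroxybutanoate (C13 and C14 diastereomers) | CC(C)(C)[Si](C)(C)O[C@H]1CC[C@@]2(C)[C@@H](CC[C@@H](C)[C@]2(O)CCC(C(O)CO[Si](C)(C)C(C)(C)C)C(=O)OC(C)(C)C)C1(C)C | intermediate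
18 | 3-{2-[3β-(tert-butyldimethylsilyloxy)-9α-hydroxy-4,4,8α,10β-tetramethyl-5α-decalin-9β-yl]ethyl}-4-hydroxydihydrofuran-2(3H)-one (diastereomers) | CC(C)(C)[Si](C)(C)O[C@H]1CC[C@@]2(C)[C@@H](CC[C@@H](C)[C@]2(O)CCC3C(O)COC3=O)C1(C)C | intermediate
19 | 3-{2-[3β,9α-dihydroxy-4,4,8α,10β-tetramethyl-5α-decalin-9β-yl]ethyl}-4-hydroxydihydrofuran-2(3H)-one (diastereomers) | O[C@H]1CC[C@@]2(C)[C@@H](CC[C@@H](C)[C@]2(O)CCC3C(O)COC3=O)C1(C)C | intermediate
20 | 3,14-di-O-acetate of 19 | CC(=O)O[C@H]1CC[C@@]2(C)[C@@H](CC[C@@H](C)[C@]2(O)CCC3C(OC(C)=O)COC3=O)C1(C)C | intermediate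
21 | 3β-acetoxy-9α-hydroxy-labd-13-en-16,15-olide | CC(=O)O[C@H]1CC[C@@]2(C)[C@@H](CC[C@@H](C)[C@]2(O)CCC2=CCOC2=O)C1(C)C | target

## Step count and risks

Total step count: 13. Longest linear sequence: 13 steps (1 and 2 to 21); 4, 10 and 16 enter as purchased reagents.

**Step 8 (key step).** The most likely failure is ring B closing through the wrong enolate: the C11 enolate of the C9 ketone adds to the less hindered C7 carbonyl and gives a constitutional isomer of the ketol. The carbinol carbon of that isomer is less crowded than C9, so long equilibration is expected to favour it. Loss of water from either ketol and a weak facial bias from C3 are further hazards.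

The fallback separates the two ring closures. It sets out from aldehyde 9 and returns at 13:
- Knoevenagel condensation of 9 with allyl 3-oxopentanoate (TiCl4, pyridine, THF, 0 °C) should give the alkylidene β-keto ester, tert-butyl (9S)-12-(allyloxycarbonyl)-9-(tert-butyldimethylsilyloxy)-6,10,10-trimethyl-5,13-dioxopentadec-11-enoate F1.
- One equivalent of KOtBu in THF should close ring A by the same Michael addition. The product rests as the stabilised β-keto ester enolate, which holds all the base and blocks both aldol closures; work-up gives the Michael adduct carrying an allyloxycarbonyl group on C6 F2.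
- Pd(PPh3)4 (zerovalent palladium) and morpholine remove the allyl ester with decarboxylation and deliver diketone 12, now isolated.
- TiCl4 and Bu3N at −78 °C (titanium-mediated crossed aldol between two ketones) enolise the unhindered ethyl ketone on its ethyl side and add it to the C9 carbonyl through a closed transition state, which should give 13.

**Step 2.** The new alkoxide may attack a ring carbonyl during work-up (hemiketal formation, or retro-Claisen expansion to a ten-membered keto lactone), and the enantioselectivity on this dione aldehyde is untested.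

The fallback removes the dione before the carbinol is made. It sets out from 3 and returns at 7:
- Acetalisation (HC(OMe)3, MeOH, acid catalyst) gives 2-(3,3-dimethoxypropyl)-2-methylcyclohexane-1,3-dione F3.
- Ring opening with aqueous NaOH gives 9,9-dimethoxy-6-methyl-5-oxononanoic acid F4.
- The trichloroacetimidate of step 4 gives tert-butyl 9,9-dimethoxy-6-methyl-5-oxononanoate F5.
- Mild aqueous acid frees tert-butyl 6-methyl-5,9-dioxononanoate F6.
- Prenylation of F6 with the borane of step 2 gives 7 directly.

**Step 9.** Condensation at the hindered C7 may be slow, and warming or traces of acid may eliminate the C9 hydroxyl from the β-hydroxy hydrazone or trigger retro-aldol cleavage.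

The fallback removes the oxygen by a radical route. It sets out from 13 and returns at 15:
- NaBH4 reduces the ketone to the 7-hydroxy compound F7.
- NaH, CS2 and MeI convert the secondary hydroxyl into the C7 S-methyl xanthate F8.
- Bu3SnH and AIBN in toluene at 80 °C (Barton–McCombie deoxygenation) give 15.

**Step 12.** The freed alkoxide may fail to displace tert-butoxide, so that no lactone forms, and basic fluoride may cause retro-aldol cleavage of the β-hydroxy ester.

The fallback uses acidic fluoride and a separate ester cleavage. It sets out from 17 and returns at 19: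
- HF·pyridine removes both silyl groups and gives the tetraol ester, tert-butyl 2-{2-[3β,9α-dihydroxy-4,4,8α,10β-tetramethyl-5α-decalin-9β-yl]ethyl}-3,4-dihydroxybutanoate F9.
- TMSOTf and 2,6-lutidine exchange the tert-butyl group for silicon while covering the hydroxyls, and mild aqueous acid work-up closes the lactone to 19.

**Step 13.** Under amine base the C9 hydroxyl may add to C14 of the new butenolide and close a tetrahydropyran, or the sequence may stop at the diacetate.

The fallback forms the double bond before C3 is freed, so that elimination and acetylation are separate. It sets out from 17 and returns at 21: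
- Bu4NF at 0 °C only gives lactone 18, now isolated.
- MsCl and Et3N give the C14 mesylate F10, which eliminates at room temperature to the 3-O-silyl butenolide F11.
- HF·pyridine gives the 3-hydroxy butenolide F12.
- Ac2O in pyridine gives 21.

## Further compounds

F1 | step 8 | tert-butyl (9S)-12-(allyloxycarbonyl)-9-(tert-butyldimethylsilyloxy)-6,10,10-trimethyl-5,13-dioxopentadec-11-enoate | CC(C)(C)OC(=O)CCCC(=O)C(C)CC[C@H](O[Si](C)(C)C(C)(C)C)C(C)(C)C=C(C(=O)CC)C(=O)OCC=C
F2 | step 8 | Michael adduct of F1 (as 12 with an allyloxycarbonyl group on C6) | CC(C)(C)[Si](C)(C)O[C@H]1CC[C@@](C(=O)CCCC(=O)OC(C)(C)C)(C)[C@@H](C(C(=O)CC)C(=O)OCC=C)C1(C)C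
F3 | step 2 | 2-(3,3-dimethoxypropyl)-2-methylcyclohexane-1,3-dione | CC1(CCC(OC)OC)C(=O)CCCC1=O
F4 | step 2 | 9,9-dimethoxy-6-methyl-5-oxononanoic acid | OC(=O)CCCC(=O)C(C)CCC(OC)OC
F5 | step 2 | tert-butyl 9,9-dimethoxy-6-methyl-5-oxononanoate | CC(C)(C)OC(=O)CCCC(=O)C(C)CCC(OC)OC
F6 | step 2 | tert-butyl 6-methyl-5,9-dioxononanoate | CC(C)(C)OC(=O)CCCC(=O)C(C)CCC=O
F7 | step 9 | tert-butyl 4-[3β-(tert-butyldimethylsilyloxy)-7,9α-dihydroxy-4,4,8α,10β-tetramethyl-5α-decalin-9β-yl]butanoate | CC(C)(C)[Si](C)(C)O[C@H]1CC[C@@]2(C)[C@@H](CC(O)[C@@H](C)[C@]2(O)CCCC(=O)OC(C)(C)C)C1(C)C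
F8 | step 9 | C7 O-(S-methyl dithiocarbonate) of F7 | CC(C)(C)[Si](C)(C)O[C@H]1CC[C@@]2(C)[C@@H](CC(OC(=S)SC)[C@@H](C)[C@]2(O)CCCC(=O)OC(C)(C)C)C1(C)C
F9 | step 12 | tert-butyl 2-{2-[3β,9α-dihydroxy-4,4,8α,10β-tetramethyl-5α-decalin-9β-yl]ethyl}-3,4-dihydroxybutanoate | O[C@H]1CC[C@@]2(C)[C@@H](CC[C@@H](C)[C@]2(O)CCC(C(O)CO)C(=O)OC(C)(C)C)C1(C)C
F10 | step 13 | C14 methanesulfonate of 18 | CC(C)(C)[Si](C)(C)O[C@H]1CC[C@@]2(C)[C@@H](CC[C@@H](C)[C@]2(O)CCC3C(OS(C)(=O)=O)COC3=O)C1(C)C
F11 | step 13 | 3β-(tert-butyldimethylsilyloxy)-9α-hydroxy-labd-13-en-16,15-olide | CC(C)(C)[Si](C)(C)O[C@H]1CC[C@@]2(C)[C@@H](CC[C@@H](C)[C@]2(O)CCC2=CCOC2=O)C1(C)C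
F12 | step 13 | 3β,9α-dihydroxy-labd-13-en-16,15-olide | O[C@H]1CC[C@@]2(C)[C@@H](CC[C@@H](C)[C@]2(O)CCC2=CCOC2=O)C1(C)C
A1 | alternative 1 | spiro dihydropyrano-fused tetronate adduct | CC(=O)O[C@H]1CC[C@@]2(C)[C@@H](CC[C@@H](C)[C@]23CCC4=C(O3)COC4=O)C1(C)C
A2 | alternative 1 | 3β-acetoxy-4,4,8α,10β-tetramethyl-9-methylene-5α-decalin | CC(=O)O[C@H]1CC[C@@]2(C)[C@@H](CC[C@@H](C)C2=C)C1(C)C
A3 | alternative 1 | tetronic acid | OC1=CC(=O)OC1
A4 | alternative 1 | formaldehyde | C=O
A5 | alternative 1 | 3-methylenefuran-2,4(3H,5H)-dione | C=C1C(=O)COC1=O
A6 | alternative 2 | spiro-dioxolanone cycloadduct with the C5=C6 silyl enol ether | CC(C)(C)[Si](C)(C)O[C@H]1CC[C@@]2(C)C(=C(O[Si](C)(C)C(C)(C)C)C[C@@H](C)[C@]23C(=O)O[C@@H](C(C)(C)C)O3)C1(C)C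
A7 | alternative 2 | ring A 2-silyloxydiene | CC1=C(C(=C)O[Si](C)(C)C(C)(C)C)C(C)(C)[C@@H](O[Si](C)(C)C(C)(C)C)CC1
A8 | alternative 2 | (2S,5Z)-2-tert-butyl-5-ethylidene-1,3-dioxolan-4-one | C/C=C1\O[C@H](C(C)(C)C)OC1=O
A9 | alternative 3 | methyl 3β-hydroxy-8-oxo-12-nordriman-11-oate | O[C@H]1CC[C@@]2(C)[C@@H](CCC(=O)[C@@H]2C(=O)OC)C1(C)C
A10 | alternative 3 | methyl (6E,10S)-10,11-epoxy-7,11-dimethyl-3-oxododec-6-enoate | COC(=O)CC(=O)CC/C=C(\C)CC[C@@H]1OC1(C)C
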